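Target came fast and then slowly in the birch run. Over the first 5.00 min its mean rate was 0.125 min⁻¹ of the charge, and from there to the last reading it was 0.00144 min⁻¹, a fall by a factor of 87.3.

| flask | starting material | free enzyme | temperature | remark | time |
|---|---|---|---|---|---|
| oak | 0.067 M | 0.01 mol% | 15 °C | run made earlier |  |
| birch | 0.15 M | 0.01 mol% | 32 °C | run made earlier |  |
| ash | 0.10 M | 0.005 mol% | 15 °C | run made earlier |  |
| north-west | 0.10 M | 0.01 mol% | 45 °C |  | 40 min |
| south | 0.10 M | 0.01 mol% |  | at 45 °C until 12 min, from then on at 20 °C | 40 min |
| south-west | 0.10 M | 0.01 mol% | 20 °C |  | 40 min |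

- oak (time / min: target / %): 8.00: 86.4; 25.0: 87.6; 50.0: 89.7; 80.0: 93.3; 120: 94.5
- birch (time / min: target / %): 5.00: 62.7; 8.00: 64.1; 15.0: 67.9; 25.0: 69.6; 40.0: 68.7; 60.0: 70.6
- ash (time / min: target / %): 12.0: 67.8; 40.0: 72.5; 60.0: 75.2; 120: 79.0

(scatter of a reading: 1 percentage point)

- a reading or a percentage of target counts all its forms, free or not

* the flask that comes out highest in amount of target, in percent of the starting material charged, or "all alike" when all lie within 1.5 percentage points (north-west / south / south-west / all alike)
* target at the end, in percent of the starting material charged, north-west
* target at the end, in percent of the starting material charged, south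
* target at the end, in percent of the starting material charged, south-west

Had the rate simply followed the starting material left, the birch readings would have allowed a fall by a factor of 3.40. The observed fall was greater, so I put the remaining factor of 25.7 on the loss of working enzyme and read the plateau as the end of the catalyst.

A mean rate summed over a working life is a capacity, N: percent of target divided by mol% of free enzyme, the total turnover number. The last birch reading gave 7060 at 32 °C, and the last ash reading gave 15800 at 15 °C. Holding the factor per degree constant, I reckoned N as 3810 at 45 °C, which at 0.01 mol% meant 38.1 % in north-west. At 20 °C the same extrapolation gave 12500, or 125 %, an estimate above the charge and no bound, so I expected south-west to end above north-west. Birch had made 62.7 % by 5.00 min, well before south's change at 12 min, so I expected south to stay level with north-west.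

The forecast named south-west as highest, with north-west at 57 % (48 % to 64 %), south at 72 % (58 % to 83 %) and south-west at 81 % (74 % to 88 %). It held that “North-west should reach its ceiling quickly”. My reckoning agreed on the order at the top but set north-west and south lower.

North-west ended at 32.7 %, south at 32.7 % and south-west at 88.0 %, so south-west stood highest.

    free enzyme → unfolded enzyme (k = 2.50 × 10⁻⁴ min⁻¹, Ea = 195 kJ mol⁻¹)
    starting material + free enzyme → target + free enzyme, rate k2*[starting material]*[free enzyme]/(1 + ([starting material]/Km2) + ([target]/Kp2)) (0.0500 M, 0.120 M, k = 5.80 × 10⁵ M⁻¹ min⁻¹, Ea = 33.0 kJ mol⁻¹)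
    free enzyme → spent catalyst (k = 0.880 min⁻¹, Ea = 88.0 kJ mol⁻¹)
    free enzyme + target ⇌ idle complex (K = 440 M⁻¹, k = 14.0 M⁻¹ min⁻¹, Ea = 49.0 kJ mol⁻¹, ΔH = −53.0 kJ mol⁻¹)
    (constants at 20 °C)

In north-west, half of the turnover was done by 2.53 s, less than the 2.8 s half-life of free enzyme towards spent catalyst at 0.0421 min. North-west's capacity thus came to 3270, below my 3810 and below the birch reading. South had 0 % free enzyme, in percent of the catalyst charged, at 12.0 min, and its target stood at 32.7 % then and 32.7 % at the end. The neighbour of north-west with 0.060 M of starting material, at the same loading, ended at 27.2 %, a capacity of 2720.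

Readings and results were generated by integration with constants of no real substance.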